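The data are calculated for substances that don't exist, noise included.

No rate constant of this chemistry is given, so whatever the reckoning uses has to be read from the larch and elm runs, which differ in the free catalyst charged.

all flasks: starting material 0.015 M
- larch: second substrate 0.015 M; protic impurity 0.015 M; free catalyst 0.20 mM; run made earlier
- elm: second substrate 0.015 M; protic impurity 0.015 M; free catalyst 0.31 mM; run made earlier
- flask: second substrate 0.0150 M; protic impurity 0.0150 M; free catalyst 0.41 mM

| run | time / min | target / % | starting material / % |
|---|---|---|---|
| larch | 0.333 | 2.3 | 89.5 |
| larch | 1.00 | 6.3 | 73.6 |
| larch | 2.00 | 11.4 | 56.3 |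
| larch | 2.50 | 13.5 | 49.8 |
| larch | 4.00 | 19.6 | 34.0 |
| larch | 5.00 | 23.1 | 27.2 |
| elm | 0.833 | 7.9 | 74.8 |
| elm | 1.50 | 13.0 | 60.3 |
| elm | 2.50 | 20.4 | 43.8 |
| elm | 3.00 | 23.8 | 37.4 |
| elm | 4.00 | 28.7 | 27.4 |
| elm | 5.00 | 32.9 | 19.8 |

(each reading ± 0.3 percentage points)

* apparent order in free catalyst when 10 % of the starting material are converted (percent change of the rate of making target for one percent more free catalyst charged)
* apparent order in second substrate when 10 % of the starting material are converted (percent change of the rate of making target for one percent more second substrate charged)
* factor on the rate of making target when 10 % of the starting material are converted if free catalyst is charged twice over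

- what is bound to the catalyst counts as converted
- no earlier run changes the charge of second substrate; that part of a forecast is a guess

The bench rule says that rate follows catalyst charged. Its ground is the balance of the reagent charged in the smaller amount, the catalyst: its charge Ctot is shared among free catalyst and any form holding it, so the rate of making target is a release constant k times the share f in the productive form times Ctot. That share depends on the substrate concentrations, which the rule takes as equal at a fixed conversion.

The larch run, down to 73.6 % starting material left, gives 4.73 min⁻¹ per catalyst charged. The elm run, down to 74.8 %, gives 4.59 min⁻¹. These lie 2.97 % apart, with a scatter of 0.3 percentage points on a reading of 6.3 %. Their mean, 4.66 min⁻¹, is T, the turnover rate: target made per minute per catalyst charged, averaged over the early part of each run rather than taken at a conversion of 10 %.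

For the flask, this reckoning gives T times 0.41 mM, or 1.91 mM min⁻¹, an order of 1 in free catalyst and a factor of 2. The rule stops where catalyst can shift the substrate itself. Here the ratio of charges is 2.73 %, below the 10 % looked at. For second substrate no run gives a number, and this reckoning commits to none.

The forecast gives 0.9, 0.7 and 1.87, slightly below this reckoning for catalyst, the middle value being by its own words a guess “This is a guess, since no run varied it”.

The flask gives 1.0 and 2.00 for free catalyst, −0.23 for second substrate, and a rate of 0.00190 M min⁻¹ at 0.237 min.

    starting material + protic impurity → quenched substrate (k = 17.0 M⁻¹ min⁻¹)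
    starting material + free catalyst ⇌ catalyst intermediate A (K = 190 M⁻¹, k = 13000 M⁻¹ min⁻¹)
    catalyst intermediate B → free catalyst + second product (k = 3.10 min⁻¹)
    catalyst intermediate A → free catalyst + target (k = 8.60 min⁻¹)
    second substrate + free catalyst ⇌ catalyst intermediate B (K = 66.0 M⁻¹, k = 11000 M⁻¹ min⁻¹)

In the flask, more second substrate lowers the rate at that conversion, and at 0.500 min catalyst intermediate B holds 23.7 % of the catalyst. For the flask charged with twice the catalyst, T gives 3.82 mM min⁻¹, and the simulated factor 2.00 on the rate gives 3.80 mM min⁻¹.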